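## Retrosynthetic overview

1. Target 17 ⇐ methyl enol ether 16 (O-demethylation) ⇐ bicyclic enol ether 14: the bridgehead C1–acyl bond is made last, by bridgehead lithiation and acylation.
2. 14 ⇐ cis-fused hydroxy hydrindenone 12: an oxidative semipinacol ring expansion makes the C1–C8 bond and the bicyclo[3.3.1]nonane (last ring event).
3. 12 ⇐ 11: an intramolecular vinylogous aldol closes the six-membered enone ring onto the cyclopentanone (second ring); 11 ⇐ ketone 7 by Claisen acylation, then prenylation anti to the C3 prenyl group (fixes the C5 bridgehead).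
4. 7 ⇐ tertiary alcohol 4: anionic oxy-Cope rearrangement and enolate alkylation (C7 and C8 of the target); 4 ⇐ 1 + 2: catalytic asymmetric γ-prenylboration, the only external source of chirality (the cyclopentane ring comes with 1).

Assumption: the enolised 2,4-dione of the target is one compound whichever enol tautomer is written; locants in each step follow the name of the compound discussed.

## Route

Step 1
Reactants: 1 2-methylcyclopent-2-en-1-one; 2 prenylboronic acid pinacol ester
Product: 4 (1S)-2-methyl-1-(2-methylbut-3-en-2-yl)cyclopent-2-en-1-ol, via pinacol borate ester 3 (not isolated)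
Conditions: (R)-3,3′-bis(2,4,6-triisopropylphenyl)-1,1′-binaphthyl-2,2′-diyl N-triflylphosphoramide (10 mol %), 4 Å molecular sieves, PhMe, −30 → 0 °C; then H2O
Reagents that add atoms: none
Why: Proposed new method: a chiral Brønsted-acid-catalysed γ-selective prenylboration of a cyclic 2-alkyl enone, in which the confined acid hydrogen-bonds to a boronate oxygen and so raises the Lewis acidity of boron, the ketone binds, and the allyl unit is delivered through its γ-carbon in a closed six-membered chair (Zimmerman–Traxler) transition state to one carbonyl face (alkenyl flank told from CH2 flank by the catalyst pocket; catalyst antipode chosen to give 1S), which also guarantees 1,2- over 1,4-addition; the closest known reaction types are the chiral phosphoric-acid-catalysed allyl- and crotylboration of aldehydes with pinacol boronates and the chiral-diol-catalysed allylboration of ketones.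

Step 2
Reactants: 4 (1S)-2-methyl-1-(2-methylbut-3-en-2-yl)cyclopent-2-en-1-ol; 5 5-bromo-2-methylpent-2-ene
Product: 7 (2R,3R)-2-methyl-2-(4-methylpent-3-en-1-yl)-3-(3-methylbut-2-en-1-yl)cyclopentan-1-one, via potassium enolate 6 (not isolated)
Conditions: KH, 18-crown-6, THF, 0 → 23 °C; then 5, −40 → 23 °C
Reagents that add atoms: none
Why: The potassium alkoxide undergoes an anionic oxy-Cope rearrangement, a suprafacial [3,3] shift that moves the allyl unit from C1 to C3 on the same ring face (1,3-chirality transfer, giving 3R as a normal prenyl group) and releases the regiodefined tetrasubstituted enolate 6, which the primary bromide alkylates anti to the adjacent prenyl group (trans-selective enolate alkylation) to set the 2R quaternary centre.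

Step 3
Reactants: 7 (2R,3R)-2-methyl-2-(4-methylpent-3-en-1-yl)-3-(3-methylbut-2-en-1-yl)cyclopentan-1-one; 8 methyl (2E)-3-methoxybut-2-enoate
Product: 9 (2R,3S)-5-[(2E)-3-methoxybut-2-enoyl]-2-methyl-2-(4-methylpent-3-en-1-yl)-3-(3-methylbut-2-en-1-yl)cyclopentan-1-one
Conditions: NaH, THF, 0 → 60 °C; then aq. HCl
Reagents that add atoms: none
Why: Crossed Claisen condensation at the only enolisable α-carbon (C5), driven by deprotonation of the product β-diketone, with C5 left epimerisable (epimer and enol mixture) so that no lasting stereocentre is formed (the C3 descriptor changes from R to S only because the ring branch now outranks the prenyl branch).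

Step 4
Reactants: 9 (2R,3S)-5-[(2E)-3-methoxybut-2-enoyl]-2-methyl-2-(4-methylpent-3-en-1-yl)-3-(3-methylbut-2-en-1-yl)cyclopentan-1-one; 10 1-bromo-3-methylbut-2-ene
Product: 11 (2R,3S,5S)-5-[(2E)-3-methoxybut-2-enoyl]-2-methyl-2-(4-methylpent-3-en-1-yl)-3,5-bis(3-methylbut-2-en-1-yl)cyclopentan-1-one
Conditions: K2CO3, acetone, 56 °C
Reagents that add atoms: none
Why: C-alkylation of the cyclic β-diketonate by the allylic bromide, which approaches the planar enolate on the face away from the C3 prenyl and C2 methyl groups, so the new prenyl group ends up trans and the acyl chain cis to the C3 prenyl group (5S), the arrangement the bridged target needs.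

Step 5
Reactants: 11 (2R,3S,5S)-5-[(2E)-3-methoxybut-2-enoyl]-2-methyl-2-(4-methylpent-3-en-1-yl)-3,5-bis(3-methylbut-2-en-1-yl)cyclopentan-1-one
Product: 12 (1R,2S,3aR,7aR)-7a-hydroxy-6-methoxy-1-methyl-1-(4-methylpent-3-en-1-yl)-2,3a-bis(3-methylbut-2-en-1-yl)-1,2,3,3a,7,7a-hexahydro-4H-inden-4-one
Conditions: LiN(i-Pr)2, THF, −78 → −30 °C; then AcOH
Reagents that add atoms: none
Why: The amide base removes a γ-hydrogen of the β-methoxy enone (the only acidic site left) and the γ-carbon of the extended enolate adds to the ring ketone in an intramolecular vinylogous aldol reaction, the tether on C5 allowing attack only on its own face, which gives the cis-fused six-membered ring with the hydroxyl syn to the C3a prenyl group (7aR).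

Step 6
Reactants: 12 (1R,2S,3aR,7aR)-7a-hydroxy-6-methoxy-1-methyl-1-(4-methylpent-3-en-1-yl)-2,3a-bis(3-methylbut-2-en-1-yl)-1,2,3,3a,7,7a-hexahydro-4H-inden-4-one
Product: 14 (1S,5R,6R,7S)-4-methoxy-6-methyl-6-(4-methylpent-3-en-1-yl)-1,7-bis(3-methylbut-2-en-1-yl)bicyclo[3.3.1]non-3-ene-2,9-dione, via C7 λ3-iodane 13 (not isolated)
Conditions: PhI(OAc)2, KOH, MeOH, 0 → 23 °C
Reagents that add atoms: none
Why: Base forms the extended enolate, trivalent iodine is taken up at the γ-carbon C7, and the λ3-iodane, an exceptional leaving group, is displaced by 1,2-shift of the antiperiplanar C7a–C1 bond (semipinacol rearrangement with retention at the migrating quaternary carbon), which expands the five-membered ring to the bridged bicycle and turns the carbinol into the C9 ketone, following the hypervalent-iodine oxidative ring expansion of fused hydroxy vinylogous esters used to reach this skeleton.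

Step 7
Reactants: 14 (1S,5R,6R,7S)-4-methoxy-6-methyl-6-(4-methylpent-3-en-1-yl)-1,7-bis(3-methylbut-2-en-1-yl)bicyclo[3.3.1]non-3-ene-2,9-dione; 15 2-methylpropanoyl chloride
Product: 16 (1S,5R,6R,7S)-4-methoxy-6-methyl-6-(4-methylpent-3-en-1-yl)-1,7-bis(3-methylbut-2-en-1-yl)-5-(2-methylpropanoyl)bicyclo[3.3.1]non-3-ene-2,9-dione
Conditions: LiN(i-Pr)2, THF, −78 °C; then 15, −78 → −40 °C
Reagents that add atoms: none
Why: Lithium diisopropylamide is expected to remove the bridgehead hydrogen next to the C9 ketone in preference to the C3 vinylic hydrogen, and the configurationally locked bridgehead carbanion, which cannot O-acylate, is C-acylated with retention by the acid chloride (bridgehead lithiation and acylation of a bicyclo[3.3.1]nonane-trione enol ether).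

Step 8
Reactants: 16 (1S,5R,6R,7S)-4-methoxy-6-methyl-6-(4-methylpent-3-en-1-yl)-1,7-bis(3-methylbut-2-en-1-yl)-5-(2-methylpropanoyl)bicyclo[3.3.1]non-3-ene-2,9-dione
Product: 17 (1S,5S,7S,8R)-4-hydroxy-8-methyl-8-(4-methylpent-3-en-1-yl)-5,7-bis(3-methylbut-2-en-1-yl)-1-(2-methylpropanoyl)bicyclo[3.3.1]non-3-ene-2,9-dione
Conditions: LiCl, DMSO, 120 °C; then aq. HCl
Reagents that add atoms: none
Why: Chloride attacks the O-methyl group in an SN2 dealkylation of the vinylogous ester (Krapcho-type), freeing the enolised β-diketone of the target without touching the alkenes or the stereocentres.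

## Compound list

1 | 2-methylcyclopent-2-en-1-one | CC1=CCCC1=O | starting material
2 | 4,4,5,5-tetramethyl-2-(3-methylbut-2-en-1-yl)-1,3,2-dioxaborolane (prenylboronic acid pinacol ester) | CC(C)=CCB1OC(C)(C)C(C)(C)O1 | starting material
3 | 4,4,5,5-tetramethyl-2-{[(1S)-2-methyl-1-(2-methylbut-3-en-2-yl)cyclopent-2-en-1-yl]oxy}-1,3,2-dioxaborolane | CC1=CCC[C@@]1(OB2OC(C)(C)C(C)(C)O2)C(C)(C)C=C | intermediate
4 | (1S)-2-methyl-1-(2-methylbut-3-en-2-yl)cyclopent-2-en-1-ol | CC1=CCC[C@@]1(O)C(C)(C)C=C | intermediate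
5 | 5-bromo-2-methylpent-2-ene | CC(C)=CCCBr | starting material
6 | potassium (3R)-2-methyl-3-(3-methylbut-2-en-1-yl)cyclopent-1-en-1-olate | [K+].[O-]C1=C(C)[C@@H](CC=C(C)C)CC1 | intermediate
7 | (2R,3R)-2-methyl-2-(4-methylpent-3-en-1-yl)-3-(3-methylbut-2-en-1-yl)cyclopentan-1-one | O=C1CC[C@H](CC=C(C)C)[C@@]1(C)CCC=C(C)C | intermediate
8 | methyl (2E)-3-methoxybut-2-enoate | CO/C(C)=C/C(=O)OC | starting material
9 | (2R,3S)-5-[(2E)-3-methoxybut-2-enoyl]-2-methyl-2-(4-methylpent-3-en-1-yl)-3-(3-methylbut-2-en-1-yl)cyclopentan-1-one (C5 epimers) | CO/C(C)=C/C(=O)C1C[C@H](CC=C(C)C)[C@@](C)(CCC=C(C)C)C1=O | intermediate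
10 | 1-bromo-3-methylbut-2-ene (prenyl bromide) | CC(C)=CCBr | starting material
11 | (2R,3S,5S)-5-[(2E)-3-methoxybut-2-enoyl]-2-methyl-2-(4-methylpent-3-en-1-yl)-3,5-bis(3-methylbut-2-en-1-yl)cyclopentan-1-one | CO/C(C)=C/C(=O)[C@]1(CC=C(C)C)C[C@H](CC=C(C)C)[C@@](C)(CCC=C(C)C)C1=O | intermediate
12 | (1R,2S,3aR,7aR)-7a-hydroxy-6-methoxy-1-methyl-1-(4-methylpent-3-en-1-yl)-2,3a-bis(3-methylbut-2-en-1-yl)-1,2,3,3a,7,7a-hexahydro-4H-inden-4-one | COC1=CC(=O)[C@]2(CC=C(C)C)C[C@H](CC=C(C)C)[C@@](C)(CCC=C(C)C)[C@]2(O)C1 | intermediate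
13 | (1R,2S,3aR,7R,7aR)-7a-hydroxy-6-methoxy-7-[methoxy(phenyl)-λ3-iodanyl]-1-methyl-1-(4-methylpent-3-en-1-yl)-2,3a-bis(3-methylbut-2-en-1-yl)-1,2,3,3a,7,7a-hexahydro-4H-inden-4-one | COC1=CC(=O)[C@]2(CC=C(C)C)C[C@H](CC=C(C)C)[C@@](C)(CCC=C(C)C)[C@]2(O)[C@H]1I(OC)c1ccccc1 | intermediate
14 | (1S,5R,6R,7S)-4-methoxy-6-methyl-6-(4-methylpent-3-en-1-yl)-1,7-bis(3-methylbut-2-en-1-yl)bicyclo[3.3.1]non-3-ene-2,9-dione | COC1=CC(=O)[C@]2(CC=C(C)C)C[C@H](CC=C(C)C)[C@@](C)(CCC=C(C)C)[C@H]1C2=O | intermediate
15 | 2-methylpropanoyl chloride | CC(C)C(Cl)=O | starting material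
16 | (1S,5R,6R,7S)-4-methoxy-6-methyl-6-(4-methylpent-3-en-1-yl)-1,7-bis(3-methylbut-2-en-1-yl)-5-(2-methylpropanoyl)bicyclo[3.3.1]non-3-ene-2,9-dione | COC1=CC(=O)[C@]2(CC=C(C)C)C[C@H](CC=C(C)C)[C@@](C)(CCC=C(C)C)[C@@]1(C(=O)C(C)C)C2=O | intermediate
17 | (1S,5S,7S,8R)-4-hydroxy-8-methyl-8-(4-methylpent-3-en-1-yl)-5,7-bis(3-methylbut-2-en-1-yl)-1-(2-methylpropanoyl)bicyclo[3.3.1]non-3-ene-2,9-dione | CC(C)=CCC[C@]1(C)[C@@H](CC=C(C)C)C[C@]2(CC=C(C)C)C(=O)[C@@]1(C(=O)C(C)C)C(=O)C=C2O | target

## Step count and risks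

Total steps: 8. Longest linear sequence: 8 (1 → 17).

The three steps most likely to fail:

Step 1 (the proposed new method). The hindered, conjugated ketone may not turn over with the pinacol boronate, or the enantioselectivity may be low. The fallback uses known chemistry, sets out from 1 and comes back at 4. Prenylmagnesium chloride (THF, −78 °C) adds to the carbonyl group of 1 through its γ-carbon to give racemic 2-methyl-1-(2-methylbut-3-en-2-yl)cyclopent-2-en-1-ol F1. This is separated by preparative chiral SFC into 4 and the unwanted (1R)-2-methyl-1-(2-methylbut-3-en-2-yl)cyclopent-2-en-1-ol F2.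

Step 2. The crowded potassium alkoxide may fragment and recombine (loss of enantiomeric purity), or the naked enolate may eliminate HBr from 5 or O-alkylate. The fallback sets out from 4 and comes back at 7, and separates the rearrangement from the alkylation while avoiding any free alkoxide. Alcohol 4 is silylated with N-(trimethylsilyl)imidazole to trimethyl{[(1S)-2-methyl-1-(2-methylbut-3-en-2-yl)cyclopent-2-en-1-yl]oxy}silane F3. F3 rearranges in a neutral, concerted siloxy-Cope reaction (PhMe, sealed tube, 200 °C) to trimethyl{[(3R)-2-methyl-3-(3-methylbut-2-en-1-yl)cyclopent-1-en-1-yl]oxy}silane F4. MeLi (THF, 0 °C) then releases the lithium enolate, which is alkylated with 5 in THF/DMPU to give 7.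

Step 7. Deprotonation at the C3 vinylic position may compete with bridgehead deprotonation, and the acid chloride may be lost to ketene formation. The fallback sets out from 14 and comes back at 16, replacing direct acylation by an aldol addition and oxidation. The bridgehead anion (LiN(i-Pr)2, THF, −78 °C) is trapped with 2-methylpropanal to give (1S,5S,6R,7S)-5-(1-hydroxy-2-methylpropyl)-4-methoxy-6-methyl-6-(4-methylpent-3-en-1-yl)-1,7-bis(3-methylbut-2-en-1-yl)bicyclo[3.3.1]non-3-ene-2,9-dione F5 (both carbinol epimers), which is oxidised with Dess–Martin periodinane (CH2Cl2, 23 °C) to 16.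

## Further compounds

F1 | step 1 | racemic 2-methyl-1-(2-methylbut-3-en-2-yl)cyclopent-2-en-1-ol | CC1=CCCC1(O)C(C)(C)C=C
F2 | step 1 | (1R)-2-methyl-1-(2-methylbut-3-en-2-yl)cyclopent-2-en-1-ol | CC1=CCC[C@]1(O)C(C)(C)C=C
F3 | step 2 | trimethyl{[(1S)-2-methyl-1-(2-methylbut-3-en-2-yl)cyclopent-2-en-1-yl]oxy}silane | CC1=CCC[C@@]1(O[Si](C)(C)C)C(C)(C)C=C
F4 | step 2 | trimethyl{[(3R)-2-methyl-3-(3-methylbut-2-en-1-yl)cyclopent-1-en-1-yl]oxy}silane | C[Si](C)(C)OC1=C(C)[C@@H](CC=C(C)C)CC1
F5 | step 7 | (1S,5S,6R,7S)-5-(1-hydroxy-2-methylpropyl)-4-methoxy-6-methyl-6-(4-methylpent-3-en-1-yl)-1,7-bis(3-methylbut-2-en-1-yl)bicyclo[3.3.1]non-3-ene-2,9-dione | COC1=CC(=O)[C@]2(CC=C(C)C)C[C@H](CC=C(C)C)[C@@](C)(CCC=C(C)C)[C@@]1(C(O)C(C)C)C2=O
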